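The synthesis rests on cutting the bond between C4 of the benzo ring and the side-chain CH2. The feature exploited is the C3 carboxyl group on the dihydrofuran ring. As a phenylacetic-acid-type carboxylate it carries divalent palladium to C4–H, the only C–H ortho to C3a (C7a bears O1). In one operation this unfunctionalised C–H bond of an enantiopure trans-2-aryl-2,3-dihydrobenzofuran-3-carboxylic acid is joined to the terminal =CH2 of the pyruvate enol ester of protected caffeic acid. That partner delivers the whole caffeoyloxypropanoate arm, one oxidation level too high. Asymmetric hydrogenation, esterification with protected (R)-danshensu and a single acidic deprotection finish the synthesis.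

Key step: step 12

Abbreviations and numbering: PMB = 4-methoxybenzyl; ArP = 3,4-bis(PMB-oxy)phenyl; the bicyclic core is numbered O1, C2, C3, C3a, C4, C5, C6, C7, C7a.

Assumption: the sense of induction of Rh2(R-PTTL)4 (2S) and of (R,R)-Et-DuPHOS (R) is taken from the closest analogues (2-aryl-2,3-dihydrobenzofuran-3-carboxylates and 2-acyloxyacrylates); if either proves opposite, the mirror-image catalyst is used.

Step 1
Reactants: 1 3,4-dihydroxybenzaldehyde
Product: 2 3,4-bis(PMB-oxy)benzaldehyde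
Conditions: PMBCl, K2CO3, DMF, 60 °C
Reagents that add atoms: 4-methoxybenzyl chloride, COc1ccc(CCl)cc1
Why: Williamson ether synthesis, in which K2CO3 deprotonates both phenols and the phenoxides displace chloride from the reactive benzylic halide while the aldehyde stays inert.

Step 2
Reactants: 2 3,4-bis(PMB-oxy)benzaldehyde
Product: 3 [3,4-bis(PMB-oxy)phenyl]methanol
Conditions: NaBH4, THF/MeOH, 0 °C
Reagents that add atoms: none
Why: Borohydride reduction of the aldehyde gives the primary benzylic alcohol and leaves the PMB ethers untouched.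

Step 3
Reactants: 4 (2,3-dimethoxyphenyl)acetic acid
Product: 6 methyl 2-(2,3-dihydroxyphenyl)acetate, via 2,3-dihydroxyphenylacetic acid 5 (not isolated)
Conditions: BBr3, CH2Cl2, −78 °C to rt; then MeOH, reflux
Reagents that add atoms: methanol, CO
Why: Lewis-acid aryl methyl ether cleavage frees the catechol, and the HBr released on adding methanol drives Fischer esterification (and reopens any benzofuranone lactone) to the methyl ester.

Step 4
Reactants: 6 methyl 2-(2,3-dihydroxyphenyl)acetate; 3 [3,4-bis(PMB-oxy)phenyl]methanol (2.3 equiv)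
Product: 7 methyl 2-{2,3-bis[(ArP)methoxy]phenyl}acetate
Conditions: PPh3, DIAD, THF, 0 °C to rt
Reagents that add atoms: none
Why: Double Mitsunobu etherification under neutral conditions alkylates both phenols with the same benzylic alcohol, so the unit next to the acetate arm later supplies C2 with its aryl group, the identical unit on the other oxygen serves as an acid-labile protecting group, and the two phenols need not be told apart.

Step 5
Reactants: 7 methyl 2-{2,3-bis[(ArP)methoxy]phenyl}acetate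
Product: 8 methyl 2-diazo-2-{2,3-bis[(ArP)methoxy]phenyl}acetate
Conditions: p-ABSA, DBU, MeCN/CH2Cl2, 0 °C to rt
Reagents that add atoms: 4-acetamidobenzenesulfonyl azide, CC(=O)Nc1ccc(cc1)S(=O)(=O)N=[N+]=[N-]
Why: Regitz diazo transfer to the DBU-generated arylacetate enolate is the standard entry to aryldiazoacetates and touches no other group.

Step 6
Reactants: 8 methyl 2-diazo-2-{2,3-bis[(ArP)methoxy]phenyl}acetate
Product: 9 methyl (2S,3R)-2-(ArP)-7-[(ArP)methoxy]-2,3-dihydrobenzofuran-3-carboxylate (cis)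
Conditions: Rh2(R-PTTL)4 [dirhodium tetrakis(N-phthaloyl-(R)-tert-leucinate)] (1 mol %), toluene, −60 °C
Reagents that add atoms: none
Why: Intramolecular 1,5 C–H insertion of the donor/acceptor rhodium carbenoid into the activated O–CH2Ar bond closes the dihydrofuran ring, the chiral carboxylate pocket should set C2 as S and deliver the kinetic cis (3R) isomer in a concerted insertion, and the meta-placed benzyl ether on O7 cannot reach the carbenoid.

Step 7
Reactants: 9 cis methyl ester (2S,3R)
Product: 11 (2S,3S)-2-(ArP)-7-[(ArP)methoxy]-2,3-dihydrobenzofuran-3-carboxylic acid (trans), via trans methyl ester 10 (not isolated)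
Conditions: NaOMe (cat.), MeOH/THF, rt; then aq NaOH, 45 °C; then 1 M HCl
Reagents that add atoms: sodium hydroxide, [Na+].[OH-] (oxygen of the new carboxyl OH)
Why: Base-mediated epimerisation through the C3 ester enolate relieves the cis strain and sets C3 as S under thermodynamic control by the untouched C2 centre, and saponification then frees the directing carboxyl group.

Step 8
Reactants: 2 3,4-bis(PMB-oxy)benzaldehyde; 12 malonic acid
Product: 13 (E)-3-(ArP)acrylic acid
Conditions: pyridine, piperidine (cat.), 90 °C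
Reagents that add atoms: none
Why: Knoevenagel–Doebner condensation with decarboxylation gives the E-cinnamic acid under thermodynamic control in a medium that does not harm PMB ethers.

Step 9
Reactants: 14 sodium pyruvate
Product: 15 4-methoxybenzyl pyruvate
Conditions: PMBCl, NaI (cat.), DMF, rt
Reagents that add atoms: 4-methoxybenzyl chloride, COc1ccc(CCl)cc1
Why: SN2 alkylation of the carboxylate by the benzylic halide forms the ester without added base, which avoids aldol self-condensation of the pyruvate.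

Step 10
Reactants: 13 (E)-3-(ArP)acrylic acid; 15 4-methoxybenzyl pyruvate
Product: 17 4-methoxybenzyl 2-{[(E)-3-(ArP)acryloyl]oxy}acrylate, via acid chloride 16 (not isolated)
Conditions: 1-chloro-N,N,2-trimethylprop-1-en-1-amine, CH2Cl2, 0 °C; then 15, Et3N, DMAP (cat.), −20 °C to rt
Reagents that add atoms: 1-chloro-N,N,2-trimethylprop-1-en-1-amine, CC(C)=C(Cl)N(C)C (supplies the chlorine of 16 only; no atom of it remains in 17)
Why: Neutral acid chloride formation spares the PMB ethers, and O-acylation of the amine-generated pyruvate enolate is the established entry to 2-acyloxyacrylates.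

Step 11
Reactants: 18 sodium (R)-3-(3,4-dihydroxyphenyl)lactate (sodium danshensu)
Product: 19 4-methoxybenzyl (R)-3-(ArP)-2-hydroxypropanoate
Conditions: PMBCl, K2CO3, DMF, rt
Reagents that add atoms: 4-methoxybenzyl chloride, COc1ccc(CCl)cc1
Why: In this chemoselective Williamson and carboxylate alkylation only the carboxylate and the phenoxides are nucleophilic with K2CO3, so the secondary alcohol stays free and the (R) centre from the chiral pool is not touched.

Step 12
Reactants: 11 trans acid (2S,3S); 17 4-methoxybenzyl 2-{[(E)-3-(ArP)acryloyl]oxy}acrylate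
Product: 20 (2S,3S)-2-(ArP)-7-[(ArP)methoxy]-4-[(Z)-2-{[(E)-3-(ArP)acryloyl]oxy}-3-oxo-3-(PMB-oxy)prop-1-enyl]-2,3-dihydrobenzofuran-3-carboxylic acid
Conditions: Pd(OAc)2 (10 mol %), Ac-Ile-OH (20 mol %), KHCO3, O2 (1 atm), t-AmylOH, 85 °C; then 1 M HCl
Reagents that add atoms: none
Why: The potassium carboxylate at C3 binds Pd(OAc)2 ligated by Ac-Ile-OH, and concerted metalation–deprotonation cleaves C4–H through a six-membered palladacycle (Pd–O–C(=O)–C3–C3a–C4). The aryl–palladium bond then adds across the terminal alkene of 17 with the aryl group going to the unsubstituted CH2, which makes the C4–C bond; palladium ends on the fully substituted alpha carbon, whose only beta hydrogens are those of the new benzylic CH2, so syn beta-hydride elimination can give only the aryl-conjugated enol ester (Z expected, aryl away from the ester), and O2 returns zerovalent palladium to the divalent state. The closest known reaction type is the carboxylate-directed, amino-acid-ligand-accelerated Fujiwara–Moritani (oxidative Heck) olefination of phenylacetic acids, together with the Heck arylation of 2-acylamino- and 2-acyloxyacrylates. No ring is closed in the product and no stereocentre is formed; C2 and C3 are spectators, and any enolisation at C3 would only return the favoured trans isomer. Site selectivity among many electron-rich arene C–H bonds is secured by the carboxylate, because C4 is the only C–H ortho to C3a (the other ortho position, C7a, carries O1) and none of the PMB or catechol rings can form a comparable chelate. Alkene selectivity is secured because the terminal 1,1-disubstituted C=CH2 inserts much faster than the 1,2-disubstituted caffeoyl C=C, and beta-acyloxy elimination is impossible since the acyloxy group sits on the carbon that bears palladium.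

Step 13
Reactants: 20 enol ester acid
Product: 21 (2S,3S)-2-(ArP)-7-[(ArP)methoxy]-4-[(2R)-2-{[(E)-3-(ArP)acryloyl]oxy}-3-oxo-3-(PMB-oxy)propyl]-2,3-dihydrobenzofuran-3-carboxylic acid
Conditions: [Rh(cod)((R,R)-Et-DuPHOS)]BF4 (5 mol %), H2 (6 bar), CH2Cl2/MeOH, rt
Reagents that add atoms: none
Why: In this chelation-controlled asymmetric hydrogenation of a 2-acyloxyacrylate the enol C=C and the acyl C=O bind the cationic monovalent rhodium centre together, so the ligand sets the new centre as R from either alkene isomer, while the caffeoyl C=C cannot chelate and the PMB groups are not hydrogenolysed by a homogeneous rhodium catalyst.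

Step 14
Reactants: 21 (2R)-acyloxy ester acid; 19 4-methoxybenzyl (R)-3-(ArP)-2-hydroxypropanoate
Product: 22 fully protected target (C3 carboxyl esterified with 19)
Conditions: EDC·HCl, DMAP (cat.), CH2Cl2, 0 °C to rt
Reagents that add atoms: none
Why: Steglich-type esterification acylates the free secondary alcohol with retention at its (R) centre, and C3 cannot be lost because the trans arrangement is the thermodynamic one.

Step 15
Reactants: 22 fully protected target
Product: 23 target CNP0201431.1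
Conditions: TFA, anisole (excess), CH2Cl2, 0 °C to rt
Reagents that add atoms: none
Why: In this acidolysis the ten PMB groups and the still more electron-rich benzyl ether on O7 ionise to stabilised benzylic cations that anisole intercepts by Friedel–Crafts alkylation (a method established for catechol bis-PMB ethers and PMB esters in sensitive molecules), whereas the enoate, the two ester links, the C2–O1 bond deactivated by the adjacent C3 ester and the four stereocentres should not react with cold TFA.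

Compound list
1 | 3,4-dihydroxybenzaldehyde | O=Cc1ccc(O)c(O)c1 | starting material
2 | 3,4-bis[(4-methoxybenzyl)oxy]benzaldehyde | O=Cc1ccc(OCc2ccc(OC)cc2)c(OCc2ccc(OC)cc2)c1 | intermediate
3 | {3,4-bis[(4-methoxybenzyl)oxy]phenyl}methanol | OCc1ccc(OCc2ccc(OC)cc2)c(OCc2ccc(OC)cc2)c1 | intermediate
4 | (2,3-dimethoxyphenyl)acetic acid | COc1cccc(CC(=O)O)c1OC | starting material
5 | (2,3-dihydroxyphenyl)acetic acid | O=C(O)Cc1cccc(O)c1O | intermediate
6 | methyl 2-(2,3-dihydroxyphenyl)acetate | COC(=O)Cc1cccc(O)c1O | intermediate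
7 | methyl 2-{2,3-bis[(ArP)methoxy]phenyl}acetate | COC(=O)Cc1cccc(OCc2ccc(OCc3ccc(OC)cc3)c(OCc3ccc(OC)cc3)c2)c1OCc1ccc(OCc2ccc(OC)cc2)c(OCc2ccc(OC)cc2)c1 | intermediate
8 | methyl 2-diazo-2-{2,3-bis[(ArP)methoxy]phenyl}acetate | COC(=O)C(=[N+]=[N-])c1cccc(OCc2ccc(OCc3ccc(OC)cc3)c(OCc3ccc(OC)cc3)c2)c1OCc1ccc(OCc2ccc(OC)cc2)c(OCc2ccc(OC)cc2)c1 | intermediate
9 | methyl (2S,3R)-2-(ArP)-7-[(ArP)methoxy]-2,3-dihydrobenzofuran-3-carboxylate (cis) | c1ccc(OCc3ccc(OCc4ccc(OC)cc4)c(OCc4ccc(OC)cc4)c3)c2c1[C@@H](C(=O)OC)[C@@H](c1ccc(OCc3ccc(OC)cc3)c(OCc3ccc(OC)cc3)c1)O2 | intermediate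
10 | methyl (2S,3S)-2-(ArP)-7-[(ArP)methoxy]-2,3-dihydrobenzofuran-3-carboxylate (trans) | c1ccc(OCc3ccc(OCc4ccc(OC)cc4)c(OCc4ccc(OC)cc4)c3)c2c1[C@H](C(=O)OC)[C@@H](c1ccc(OCc3ccc(OC)cc3)c(OCc3ccc(OC)cc3)c1)O2 | intermediate
11 | (2S,3S)-2-(ArP)-7-[(ArP)methoxy]-2,3-dihydrobenzofuran-3-carboxylic acid (trans) | c1ccc(OCc3ccc(OCc4ccc(OC)cc4)c(OCc4ccc(OC)cc4)c3)c2c1[C@H](C(=O)O)[C@@H](c1ccc(OCc3ccc(OC)cc3)c(OCc3ccc(OC)cc3)c1)O2 | intermediate
12 | malonic acid | O=C(O)CC(=O)O | starting material
13 | (E)-3-{3,4-bis[(4-methoxybenzyl)oxy]phenyl}acrylic acid | O=C(O)/C=C/c1ccc(OCc2ccc(OC)cc2)c(OCc2ccc(OC)cc2)c1 | intermediate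
14 | sodium pyruvate | CC(=O)C(=O)[O-].[Na+] | starting material
15 | 4-methoxybenzyl pyruvate | CC(=O)C(=O)OCc1ccc(OC)cc1 | intermediate
16 | (E)-3-{3,4-bis[(4-methoxybenzyl)oxy]phenyl}acryloyl chloride | O=C(Cl)/C=C/c1ccc(OCc2ccc(OC)cc2)c(OCc2ccc(OC)cc2)c1 | intermediate
17 | 4-methoxybenzyl 2-{[(E)-3-(ArP)acryloyl]oxy}acrylate | C=C(OC(=O)/C=C/c1ccc(OCc2ccc(OC)cc2)c(OCc2ccc(OC)cc2)c1)C(=O)OCc1ccc(OC)cc1 | intermediate
18 | sodium (R)-3-(3,4-dihydroxyphenyl)-2-hydroxypropanoate (sodium danshensu) | [Na+].[O-]C(=O)[C@H](O)Cc1ccc(O)c(O)c1 | starting material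
19 | 4-methoxybenzyl (R)-3-(ArP)-2-hydroxypropanoate | O[C@H](Cc1ccc(OCc2ccc(OC)cc2)c(OCc2ccc(OC)cc2)c1)C(=O)OCc1ccc(OC)cc1 | intermediate
20 | (2S,3S)-4-[(Z)-enol ester] acid, product of the C–H olefination | O=C(/C=C/c1ccc(OCc2ccc(OC)cc2)c(OCc2ccc(OC)cc2)c1)O/C(=C\c1ccc(OCc3ccc(OCc4ccc(OC)cc4)c(OCc4ccc(OC)cc4)c3)c2c1[C@H](C(=O)O)[C@@H](c1ccc(OCc3ccc(OC)cc3)c(OCc3ccc(OC)cc3)c1)O2)C(=O)OCc1ccc(OC)cc1 | intermediate
21 | (2S,3S)-4-[(2R)-2-acyloxy-3-oxo-3-(PMB-oxy)propyl] acid | O=C(/C=C/c1ccc(OCc2ccc(OC)cc2)c(OCc2ccc(OC)cc2)c1)O[C@H](Cc1ccc(OCc3ccc(OCc4ccc(OC)cc4)c(OCc4ccc(OC)cc4)c3)c2c1[C@H](C(=O)O)[C@@H](c1ccc(OCc3ccc(OC)cc3)c(OCc3ccc(OC)cc3)c1)O2)C(=O)OCc1ccc(OC)cc1 | intermediate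
22 | fully protected target (ten PMB groups, one ArP-methyl ether on O7) | O=C(/C=C/c1ccc(OCc2ccc(OC)cc2)c(OCc2ccc(OC)cc2)c1)O[C@H](Cc1ccc(OCc3ccc(OCc4ccc(OC)cc4)c(OCc4ccc(OC)cc4)c3)c2c1[C@H](C(=O)O[C@H](Cc1ccc(OCc3ccc(OC)cc3)c(OCc3ccc(OC)cc3)c1)C(=O)OCc1ccc(OC)cc1)[C@@H](c1ccc(OCc3ccc(OC)cc3)c(OCc3ccc(OC)cc3)c1)O2)C(=O)OCc1ccc(OC)cc1 | intermediate
23 | CNP0201431.1, (2S,3S) core, both lactate centres (R) | O=C(/C=C/c1ccc(O)c(O)c1)O[C@H](Cc1ccc(O)c2c1[C@H](C(=O)O[C@H](Cc1ccc(O)c(O)c1)C(=O)O)[C@@H](c1ccc(O)c(O)c1)O2)C(=O)O | target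

Total step count: 15. Longest linear sequence: 10 steps (1, 2, 4, 5, 6, 7, 12, 13, 14, 15).

Steps most likely to fail

Step 12. Migratory insertion of the 1,1-disubstituted, donor- and acceptor-substituted alkene into the crowded palladacycle may be slower than catalyst decay. The enol ester may also pass its acyl group to carboxylate or solvent during long heating with KHCO3. The fallback makes the same bond by a Mizoroki–Heck reaction of a pre-installed C4 bromide; it sets out from 4 and comes back at 20.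
- NBS in MeCN should brominate 4 para to the unhindered 3-methoxy group to give 2-(6-bromo-2,3-dimethoxyphenyl)acetic acid F1.
- BBr3 and then methanol lead through 2-(6-bromo-2,3-dihydroxyphenyl)acetic acid F2 to methyl 2-(6-bromo-2,3-dihydroxyphenyl)acetate F3.
- Double Mitsunobu etherification with 3 gives the brominated bis(benzyl) ether F4, and diazo transfer gives the brominated diazo ester F5.
- Insertion with Rh2(R-PTTL)4 gives the cis-4-bromo ester F6, catalytic NaOMe the trans-4-bromo ester F7, and NaOH the trans-4-bromo acid F8.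
- Heck coupling of F8 with 17 (Pd(OAc)2, P(o-tol)3, Et3N, DMF, 90 °C) returns to 20.

Step 13. If the hindered trisubstituted enol ester binds slowly, reduction of the caffeoyl C=C may compete, and facial selectivity may drop in a mismatched pairing with the resident stereocentres. The fallback replaces C=C hydrogenation by C=O reduction; it sets out from 20 and comes back at 21.
- 4-Methoxybenzyl alcohol and K2CO3 in THF at 0 °C take the acyl group off the enol ester (exchange at the PMB ester is degenerate) and give the arylpyruvate acid F9.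
- (+)-B-Chlorodiisopinocampheylborane in THF at −25 °C, the enantiomer that gives (R)-aryllactates, reduces the ketone to the (R)-hydroxy ester acid F10.
- Acylation of F10 with acid chloride 16 and pyridine, followed by an aqueous NaHCO3 wash that hydrolyses any mixed anhydride at the C3 carboxyl group, gives 21.

Step 14. The crowded activated C3 acyl group may acylate the hindered alcohol slowly. This leaves time for rearrangement to the N-acylurea and for enolisation of the activated acyl group, with ketene formation or beta-elimination of the O1 phenoxide that opens the dihydrofuran ring. The fallback uses the carboxylate as nucleophile instead of activating it; it sets out from 19 and 21 and comes back at 22.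
- Appel bromination of 19 (CBr4, PPh3, CH2Cl2, 0 °C) with inversion gives 4-methoxybenzyl (S)-2-bromo-3-(ArP)propanoate F11.
- The caesium carboxylate of 21 (Cs2CO3, DMF, 0 °C to rt) displaces bromide in an SN2 reaction with a second inversion, so 22 is reached with the (R) configuration.

Further compounds
F1 | step 12 | 2-(6-bromo-2,3-dimethoxyphenyl)acetic acid | COc1ccc(Br)c(CC(=O)O)c1OC
F2 | step 12 | 2-(6-bromo-2,3-dihydroxyphenyl)acetic acid | O=C(O)Cc1c(Br)ccc(O)c1O
F3 | step 12 | methyl 2-(6-bromo-2,3-dihydroxyphenyl)acetate | COC(=O)Cc1c(Br)ccc(O)c1O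
F4 | step 12 | methyl 2-{6-bromo-2,3-bis[(ArP)methoxy]phenyl}acetate | COC(=O)Cc1c(Br)ccc(OCc2ccc(OCc3ccc(OC)cc3)c(OCc3ccc(OC)cc3)c2)c1OCc1ccc(OCc2ccc(OC)cc2)c(OCc2ccc(OC)cc2)c1
F5 | step 12 | methyl 2-diazo-2-{6-bromo-2,3-bis[(ArP)methoxy]phenyl}acetate | COC(=O)C(=[N+]=[N-])c1c(Br)ccc(OCc2ccc(OCc3ccc(OC)cc3)c(OCc3ccc(OC)cc3)c2)c1OCc1ccc(OCc2ccc(OC)cc2)c(OCc2ccc(OC)cc2)c1
F6 | step 12 | methyl (2S,3R)-4-bromo-2-(ArP)-7-[(ArP)methoxy]-2,3-dihydrobenzofuran-3-carboxylate (cis) | Brc1ccc(OCc3ccc(OCc4ccc(OC)cc4)c(OCc4ccc(OC)cc4)c3)c2c1[C@@H](C(=O)OC)[C@@H](c1ccc(OCc3ccc(OC)cc3)c(OCc3ccc(OC)cc3)c1)O2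
F7 | step 12 | methyl (2S,3S)-4-bromo-2-(ArP)-7-[(ArP)methoxy]-2,3-dihydrobenzofuran-3-carboxylate (trans) | Brc1ccc(OCc3ccc(OCc4ccc(OC)cc4)c(OCc4ccc(OC)cc4)c3)c2c1[C@H](C(=O)OC)[C@@H](c1ccc(OCc3ccc(OC)cc3)c(OCc3ccc(OC)cc3)c1)O2
F8 | step 12 | (2S,3S)-4-bromo-2-(ArP)-7-[(ArP)methoxy]-2,3-dihydrobenzofuran-3-carboxylic acid (trans) | Brc1ccc(OCc3ccc(OCc4ccc(OC)cc4)c(OCc4ccc(OC)cc4)c3)c2c1[C@H](C(=O)O)[C@@H](c1ccc(OCc3ccc(OC)cc3)c(OCc3ccc(OC)cc3)c1)O2
F9 | step 13 | (2S,3S)-2-(ArP)-7-[(ArP)methoxy]-4-[2,3-dioxo-3-(PMB-oxy)propyl]-2,3-dihydrobenzofuran-3-carboxylic acid | O=C(Cc1ccc(OCc3ccc(OCc4ccc(OC)cc4)c(OCc4ccc(OC)cc4)c3)c2c1[C@H](C(=O)O)[C@@H](c1ccc(OCc3ccc(OC)cc3)c(OCc3ccc(OC)cc3)c1)O2)C(=O)OCc1ccc(OC)cc1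
F10 | step 13 | (2S,3S)-2-(ArP)-7-[(ArP)methoxy]-4-[(2R)-2-hydroxy-3-oxo-3-(PMB-oxy)propyl]-2,3-dihydrobenzofuran-3-carboxylic acid | O[C@H](Cc1ccc(OCc3ccc(OCc4ccc(OC)cc4)c(OCc4ccc(OC)cc4)c3)c2c1[C@H](C(=O)O)[C@@H](c1ccc(OCc3ccc(OC)cc3)c(OCc3ccc(OC)cc3)c1)O2)C(=O)OCc1ccc(OC)cc1
F11 | step 14 | 4-methoxybenzyl (S)-2-bromo-3-(ArP)propanoate | Br[C@@H](Cc1ccc(OCc2ccc(OC)cc2)c(OCc2ccc(OC)cc2)c1)C(=O)OCc1ccc(OC)cc1
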